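## Retrosynthetic overview

1. Target 12 ⇐ bis(benzyl ether) 11 (hydrogenolysis) ⇐ alcohol 10 (acetylation) ⇐ aldehyde 9 (reduction).
2. Key disconnection of 9: the C2–C3 and C1–C8a bonds of ring B are made in one oxidative annulation of aldehyde 5 with cinnamyl acetate 8. The α-carbon of 5, normally a nucleophile, reacts as an electrophilic enamine radical cation (an enolonium equivalent) with the nucleophilic alkene carbon of 8.
3. Ring order: both benzene rings are bought; ring B is the only ring formed, in the key step (C–C bond first, then Friedel–Crafts closure onto ring A).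
4. 5 ⇐ eugenol 1; 8 ⇐ 4-allyl-2,6-dimethoxyphenol 6 by allylic C–H acetoxylation, which already installs one acetate of the target.

Assumption: reagents such as benzyl bromide and acetic anhydride are not numbered, and the sense of induction in step 6 is taken from the usual shielding model of the imidazolidinone catalyst.

## Route

Step 1
Reactants: 1 eugenol (4-allyl-2-methoxyphenol)
Product: 2 4-allyl-1-(benzyloxy)-2-methoxybenzene
Conditions: BnBr, K2CO3, DMF, rt
Reagents that add atoms: benzyl bromide, BrCc1ccccc1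
Why: Williamson ether synthesis (phenoxide SN2 on benzyl bromide) masks the phenol against the later one-electron oxidant; no stereocentre is involved.

Step 2
Reactants: 2 4-allyl-1-(benzyloxy)-2-methoxybenzene
Product: 4 3-[4-(benzyloxy)-3-methoxyphenyl]propan-1-ol, via B-alkyl-9-BBN adduct 3 (not isolated)
Conditions: 9-BBN, THF, 0 °C to rt; then NaOH, H2O2, 0 °C to rt
Reagents that add atoms: hydrogen peroxide, OO (the hydroxyl oxygen of 4); 9-borabicyclo[3.3.1]nonane, B1C2CCCC1CCC2 (the boron unit of 3 only)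
Why: Anti-Markovnikov hydroboration–oxidation places boron, then oxygen, on the terminal carbon of the allyl group; no stereocentre is formed.

Step 3
Reactants: 4 3-[4-(benzyloxy)-3-methoxyphenyl]propan-1-ol
Product: 5 3-[4-(benzyloxy)-3-methoxyphenyl]propanal
Conditions: TEMPO (10 mol%), PhI(OAc)2, CH2Cl2, rt
Reagents that add atoms: none
Why: Oxoammonium (TEMPO/PhI(OAc)2) oxidation of a primary alcohol stops at the aldehyde under anhydrous conditions and leaves the electron-rich arene and the benzyl ether alone.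

Step 4
Reactants: 6 4-allyl-2,6-dimethoxyphenol
Product: 7 5-allyl-2-(benzyloxy)-1,3-dimethoxybenzene
Conditions: BnBr, K2CO3, DMF, 60 °C
Reagents that add atoms: benzyl bromide, BrCc1ccccc1
Why: Williamson ether synthesis on the hindered but acidic 2,6-dimethoxyphenol, as is routine for syringyl phenols; no stereocentre is involved.

Step 5
Reactants: 7 5-allyl-2-(benzyloxy)-1,3-dimethoxybenzene
Product: 8 (E)-3-[4-(benzyloxy)-3,5-dimethoxyphenyl]prop-2-en-1-yl acetate
Conditions: Pd(OAc)2 (10 mol%), 1,4-benzoquinone (2 equiv), 4 Å MS, DMSO/AcOH (1:1), 40 °C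
Reagents that add atoms: acetic acid, CC(O)=O
Why: Allylic C–H acetoxylation, in which divalent palladium cleaves the allylic/benzylic C–H bond to a π-allyl complex and acetate attacks the terminus remote from the aryl ring, gives the conjugated linear E acetate while benzoquinone returns zerovalent palladium to the divalent state.

Step 6
Reactants: 5 3-[4-(benzyloxy)-3-methoxyphenyl]propanal, 8 (E)-3-[4-(benzyloxy)-3,5-dimethoxyphenyl]prop-2-en-1-yl acetate
Product: 10 [(1S,2R,3R)-7-(benzyloxy)-1-[4-(benzyloxy)-3,5-dimethoxyphenyl]-3-(hydroxymethyl)-6-methoxy-1,2,3,4-tetrahydronaphthalen-2-yl]methyl acetate, via tetralin aldehyde 9 (not isolated)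
Conditions: (2S,5S)-5-benzyl-2-tert-butyl-3-methylimidazolidin-4-one·TFA (20 mol%), [Fe(phen)3](SbF6)3 (2.5 equiv), Na2HPO4 (2.5 equiv), acetone, −30 °C; aqueous work-up, then NaBH4, MeOH/CH2Cl2, 0 °C
Reagents that add atoms: none
Why: Proposed new method: the enamine of 5 is oxidised by trivalent iron to a 3π-electron radical cation that is electrophilic at the aldehyde α-carbon, which adds to the alkene carbon of 8 remote from the aryl ring on the Si face left open by the catalyst benzyl group (C3 = R) through an open transition state with the styrenyl terminus anti to the iminium unit (C2/C3 trans), after which the p-alkoxybenzylic radical is oxidised to the cation and trapped para to the methoxy group of ring A in a chair-like Friedel–Crafts closure with the aryl group equatorial (C1/C2 trans), the closest known reaction type being the organo-SOMO radical-polar crossover [4+2] cycloaddition of 3-arylpropanals with terminal styrenes, here followed by routine NaBH4 reduction of the aldehyde.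

Step 7
Reactants: 10 [(1S,2R,3R)-7-(benzyloxy)-1-[4-(benzyloxy)-3,5-dimethoxyphenyl]-3-(hydroxymethyl)-6-methoxy-1,2,3,4-tetrahydronaphthalen-2-yl]methyl acetate
Product: 11 [(1S,2R,3R)-7-(benzyloxy)-1-[4-(benzyloxy)-3,5-dimethoxyphenyl]-6-methoxy-1,2,3,4-tetrahydronaphthalene-2,3-diyl]bis(methylene) diacetate
Conditions: Ac2O, pyridine, DMAP (cat.), CH2Cl2, rt
Reagents that add atoms: acetic anhydride, CC(=O)OC(C)=O
Why: DMAP-catalysed acetylation (nucleophilic acyl transfer) of the only free hydroxyl group touches no stereocentre.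

Step 8
Reactants: 11 [(1S,2R,3R)-7-(benzyloxy)-1-[4-(benzyloxy)-3,5-dimethoxyphenyl]-6-methoxy-1,2,3,4-tetrahydronaphthalene-2,3-diyl]bis(methylene) diacetate
Product: 12 [(1S,2R,3R)-7-hydroxy-1-(4-hydroxy-3,5-dimethoxyphenyl)-6-methoxy-1,2,3,4-tetrahydronaphthalene-2,3-diyl]bis(methylene) diacetate (CNP0265800.1)
Conditions: H2 (1 atm), 10% Pd/C, EtOAc/EtOH, rt
Reagents that add atoms: none
Why: Catalytic hydrogenolysis cleaves only the two benzyl aryl ethers and leaves the alkyl acetates, the aryl methyl ethers and the three stereocentres untouched under neutral conditions.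

## Compound list

1 | eugenol (4-allyl-2-methoxyphenol) | COc1cc(CC=C)ccc1O | starting material
2 | 4-allyl-1-(benzyloxy)-2-methoxybenzene | COc1cc(CC=C)ccc1OCc1ccccc1 | intermediate
3 | 9-{3-[4-(benzyloxy)-3-methoxyphenyl]propyl}-9-borabicyclo[3.3.1]nonane | COc1cc(CCCB2C3CCCC2CCC3)ccc1OCc1ccccc1 | intermediate
4 | 3-[4-(benzyloxy)-3-methoxyphenyl]propan-1-ol | COc1cc(CCCO)ccc1OCc1ccccc1 | intermediate
5 | 3-[4-(benzyloxy)-3-methoxyphenyl]propanal | COc1cc(CCC=O)ccc1OCc1ccccc1 | intermediate
6 | 4-allyl-2,6-dimethoxyphenol | COc1cc(CC=C)cc(OC)c1O | starting material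
7 | 5-allyl-2-(benzyloxy)-1,3-dimethoxybenzene | COc1cc(CC=C)cc(OC)c1OCc1ccccc1 | intermediate
8 | (E)-3-[4-(benzyloxy)-3,5-dimethoxyphenyl]prop-2-en-1-yl acetate | COc1cc(/C=C/COC(C)=O)cc(OC)c1OCc1ccccc1 | intermediate
9 | [(1S,2R,3R)-7-(benzyloxy)-1-[4-(benzyloxy)-3,5-dimethoxyphenyl]-3-formyl-6-methoxy-1,2,3,4-tetrahydronaphthalen-2-yl]methyl acetate | COc1cc2c(cc1OCc1ccccc1)[C@H](c1cc(OC)c(OCc3ccccc3)c(OC)c1)[C@@H](COC(C)=O)[C@H](C=O)C2 | intermediate
10 | [(1S,2R,3R)-7-(benzyloxy)-1-[4-(benzyloxy)-3,5-dimethoxyphenyl]-3-(hydroxymethyl)-6-methoxy-1,2,3,4-tetrahydronaphthalen-2-yl]methyl acetate | COc1cc2c(cc1OCc1ccccc1)[C@H](c1cc(OC)c(OCc3ccccc3)c(OC)c1)[C@@H](COC(C)=O)[C@H](CO)C2 | intermediate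
11 | [(1S,2R,3R)-7-(benzyloxy)-1-[4-(benzyloxy)-3,5-dimethoxyphenyl]-6-methoxy-1,2,3,4-tetrahydronaphthalene-2,3-diyl]bis(methylene) diacetate | COc1cc2c(cc1OCc1ccccc1)[C@H](c1cc(OC)c(OCc3ccccc3)c(OC)c1)[C@@H](COC(C)=O)[C@H](COC(C)=O)C2 | intermediate
12 | [(1S,2R,3R)-7-hydroxy-1-(4-hydroxy-3,5-dimethoxyphenyl)-6-methoxy-1,2,3,4-tetrahydronaphthalene-2,3-diyl]bis(methylene) diacetate | COc1cc2c(cc1O)[C@H](c1cc(OC)c(O)c(OC)c1)[C@@H](COC(C)=O)[C@H](COC(C)=O)C2 | target

## Step count and risks

Total step count: 8. Longest linear sequence: 6 (steps 1, 2, 3, 6, 7, 8).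

**Most likely to fail, first: step 6.** Alkene 8 is 1,2-disubstituted and easily oxidised, so radical capture may be slow and the alkene may itself be oxidised. The acetate can also compete with ring A for the benzylic cation. The C2/C3 relationship is set in an open transition state, so a C2 epimer may form; it is a diastereomer and is removed by chromatography at 10, leaving the ee set by the catalyst-controlled C3 centre.

The fallback sets out from 5 (and uses 8 again) and comes back at 11, replacing catalyst control by an auxiliary-controlled radical-polar crossover annulation of an α-bromo imide. Pinnick oxidation of 5 (NaClO2, NaH2PO4, 2-methyl-2-butene) gives 3-[4-(benzyloxy)-3-methoxyphenyl]propanoic acid F1. Its pivaloyl mixed anhydride acylates lithiated (S)-4-benzyloxazolidin-2-one to give (4S)-4-benzyl-3-{3-[4-(benzyloxy)-3-methoxyphenyl]propanoyl}-1,3-oxazolidin-2-one F2. Boron enolate bromination (Bu2BOTf, iPr2NEt, then NBS) gives (4S)-4-benzyl-3-{2-bromo-3-[4-(benzyloxy)-3-methoxyphenyl]propanoyl}-1,3-oxazolidin-2-one F3; either C2 epimer serves, because this centre becomes a radical. Under visible light with Ir(ppy)3, Mg(ClO4)2 and 2,6-lutidine, the chelated α-imide radical of F3 adds to 8 on the face opposite the auxiliary benzyl group. The benzylic radical is oxidised to the cation and closes onto ring A with loss of HBr, giving [(1S,2R,3R)-3-{[(4S)-4-benzyl-2-oxo-1,3-oxazolidin-3-yl]carbonyl}-7-(benzyloxy)-1-[4-(benzyloxy)-3,5-dimethoxyphenyl]-6-methoxy-1,2,3,4-tetrahydronaphthalen-2-yl]methyl acetate F4. LiBH4 removes the auxiliary and the acetate to give [(1S,2R,3R)-7-(benzyloxy)-1-[4-(benzyloxy)-3,5-dimethoxyphenyl]-6-methoxy-1,2,3,4-tetrahydronaphthalene-2,3-diyl]dimethanol F5, and Ac2O/pyridine acetylates both hydroxyls to reach 11.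

**Second: step 5.** The electron-rich allylarene may isomerise to the propenylarene or give branched acetate.

The fallback sets out from 7 and comes back at 8 by an isomerise-then-oxidise sequence. RuHCl(CO)(PPh3)3 (cat., toluene, 80 °C) moves the double bond into conjugation to give 2-(benzyloxy)-1,3-dimethoxy-5-[(E)-prop-1-en-1-yl]benzene F6. DDQ in wet 1,4-dioxane oxidises the allylic methyl group to give (E)-3-[4-(benzyloxy)-3,5-dimethoxyphenyl]prop-2-enal F7. Luche reduction (NaBH4, CeCl3·7H2O, MeOH) gives (E)-3-[4-(benzyloxy)-3,5-dimethoxyphenyl]prop-2-en-1-ol F8, and Ac2O/pyridine gives 8.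

**Third: step 3.** Aldehyde 5 is enolisable and air-sensitive, and must be clean and fresh for step 6.

The fallback sets out from 2 and comes back at 5, bypassing 3 and 4. It is a direct, aldehyde-selective, nitrite-co-catalysed Wacker-type oxidation of the terminal alkene (PdCl2(PhCN)2, CuCl2, AgNO2, tBuOH/MeNO2, O2), so 5 is made and used without passing through the alcohol. This fallback makes no new compound (F0).

## Further compounds

F1 | step 6 | 3-[4-(benzyloxy)-3-methoxyphenyl]propanoic acid | COc1cc(CCC(O)=O)ccc1OCc1ccccc1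
F2 | step 6 | (4S)-4-benzyl-3-{3-[4-(benzyloxy)-3-methoxyphenyl]propanoyl}-1,3-oxazolidin-2-one | COc1cc(CCC(=O)N2[C@@H](Cc3ccccc3)COC2=O)ccc1OCc1ccccc1
F3 | step 6 | (4S)-4-benzyl-3-{2-bromo-3-[4-(benzyloxy)-3-methoxyphenyl]propanoyl}-1,3-oxazolidin-2-one (both C2 epimers) | COc1cc(CC(Br)C(=O)N2[C@@H](Cc3ccccc3)COC2=O)ccc1OCc1ccccc1
F4 | step 6 | [(1S,2R,3R)-3-{[(4S)-4-benzyl-2-oxo-1,3-oxazolidin-3-yl]carbonyl}-7-(benzyloxy)-1-[4-(benzyloxy)-3,5-dimethoxyphenyl]-6-methoxy-1,2,3,4-tetrahydronaphthalen-2-yl]methyl acetate | COc1cc2c(cc1OCc1ccccc1)[C@H](c1cc(OC)c(OCc3ccccc3)c(OC)c1)[C@@H](COC(C)=O)[C@H](C(=O)N1[C@@H](Cc3ccccc3)COC1=O)C2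
F5 | step 6 | [(1S,2R,3R)-7-(benzyloxy)-1-[4-(benzyloxy)-3,5-dimethoxyphenyl]-6-methoxy-1,2,3,4-tetrahydronaphthalene-2,3-diyl]dimethanol | COc1cc2c(cc1OCc1ccccc1)[C@H](c1cc(OC)c(OCc3ccccc3)c(OC)c1)[C@@H](CO)[C@H](CO)C2
F6 | step 5 | 2-(benzyloxy)-1,3-dimethoxy-5-[(E)-prop-1-en-1-yl]benzene | COc1cc(/C=C/C)cc(OC)c1OCc1ccccc1
F7 | step 5 | (E)-3-[4-(benzyloxy)-3,5-dimethoxyphenyl]prop-2-enal | COc1cc(/C=C/C=O)cc(OC)c1OCc1ccccc1
F8 | step 5 | (E)-3-[4-(benzyloxy)-3,5-dimethoxyphenyl]prop-2-en-1-ol | COc1cc(/C=C/CO)cc(OC)c1OCc1ccccc1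
F0 | step 3 | none | none
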